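# Proposed synthesis of methyl 2-[(3R,5S)-3,5-dimethyl-5-[(7E,9E,12Z)-pentadeca-7,9,12-trien-1-yl]-1,2-dioxolan-3-yl]acetate (29)

Locants used throughout: ring atoms O1, O2, C3 (acetate-bearing), C4, C5 (chain-bearing); side chain C1'–C15'.

## The problem

The target 29 is a 1,2-dioxolane in which C3 carries a methyl group and the CH2CO2Me arm, and C5 carries a methyl group and a pentadeca-7,9,12-trienyl chain. Both stereocentres are fully substituted, oxygen-bearing carbons separated by the C4 methylene, with the two methyl groups trans [(3R,5S)]. Neither has a hydrogen, so nothing can be repaired by epimerisation, and a 1,3-relationship across a CH2 group in an open-chain precursor gives no dependable relay; each centre must be set by a reagent, or both by one symmetric operation. The chain contains a (7'E,9'E)-diene and a (12'Z)-alkene flanking the C11' methylene, whose doubly allylic hydrogens are lost to strong base in polar media (conjugation) and to radicals. O1–O2 is the weakest bond of the molecule: once it exists, Grignard and organolithium reagents, hydrides, phosphines, low-valent metals and hydrogenation are excluded, and the ester lies β to O2, so enolisation can expel the peroxide. Yet the chain is most simply assembled with exactly such reagents. The feature that opens a way out is that O1 and O2 sit on two tertiary carbons in a 1,3-relationship: the ring is a 1,3-diol less two hydrogens. If both oxygens are first placed on C3 and C5 as alcohol oxygens of the right configuration, the ring can be closed at the O–O bond alone, late, without breaking either C–O bond.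

## Retrosynthesis

**Ester arm.** The ester C–O bond and the oxidation level of its carbon are adjusted first: 29 goes back through acid 28 and aldehyde 27 to alcohol 26 and its silyl ether 25. The arm is carried as a silylated 2-hydroxyethyl group because an ester β to a free aminooxy group would acylate it, and a β-hydroxy ester would not survive the alkoxide chemistry needed earlier. The skeleton is unchanged, but only inert functionality remains; the forward steps must be non-basic and non-reducing.

**O1–O2 bond.** In 25 only the peroxide bond is cut, and an N2 unit is inserted in the retro-direction: 25 comes from the cyclic hyponitrite 24, that from the cyclic hydrazine 23, and both from the open bis(aminooxy) compound 22 by N–N bond formation. Cutting C3–O2 or C5–O1 would demand clean inversion at a fully substituted carbon; cutting C4–C5 would demand a catalyst-controlled annulation. The O–O cut alone lets both stereocentres be made as alcohols and lets every C–C bond of the chain be made while no peroxide exists. 22 has no ring and no weak bond. The forward reaction must oxidise two NH2 groups beside a triene and must end in O–O coupling, not fragmentation.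

**C9'=C10' bond.** The diene is cut at its inner double bond: 22 goes back, through its bis(phthalimide) 21, to enal 16 and sulfone 19. This is the bond whose formation creates the doubly allylic C11' methylene, so it is placed after the strongly basic N–O bond formation. The price is that the aminooxy groups must be masked as imides while an aldehyde is present. A cut at C7'=C8' would need an allylic carbanion that is itself prone to isomerise. 16 lacks six carbons and two alkenes; the forward step must be E-selective.

**C7'=C8' bond and N-protection.** Enal 16 comes from terminal alkene 15 by exchange of its terminal CH2 for a CH–CHO unit (metathesis), and 15 from the free bis(aminooxy) compound 14 by cutting four imide N–C bonds. Metathesis is chosen over a stepwise oxidation–olefination because it tolerates the imides and gives the (E)-enal directly.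

**Two N–O bonds.** 14 goes back to the ditertiary diol 12 by cutting both O–N bonds. Bond formation at oxygen is the only way to reach a tertiary alkoxyamine with retention. It is done on the potassium alkoxides while the chain is still a plain terminal alkene, because a tertiary potassium alkoxide in a dipolar solvent is a known agent for conjugating skipped polyenes.

**C2'–C3' bond.** 12 is cut between C2' and C3' into tosylate 9 and the Grignard reagent 11 made from bromide 10. An sp3–sp3 coupling is possible here only because no peroxide is present; it removes six chain carbons in one step.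

**Desymmetrisation.** 9 comes from mono-silyl ether 8 and that from the C2-symmetric tetraol 7. Its two primary hydroxyls are homotopic, so differentiation costs a statistical step but raises no stereochemical question.

**C3–O and C5–O stereocentres.** 7 comes from bis-epoxide 6 by hydride delivery to the two secondary epoxide carbons, and 6 from the diene diol 5 by two reagent-controlled epoxidations. Both quaternary centres are thus set by the same proven reaction, and the double event purifies the C2-symmetric product statistically.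

**Core carbon skeleton.** 5 is cut at both methyl–alkene bonds and both alkene–CH2OH bonds, back to the skipped diyne 3 through the bis(alkenylalane) 4; 3 comes from 1 and 2 by one C–C bond.

**Sulfone.** 19 comes from sulfide 18 and that from the commercial (Z)-alcohol 17, which supplies C10'–C15' with the (Z)-alkene already in place.

## Roads not taken

**Alternative 1:** The cut is at the two exocyclic bonds C3–CH2 and C5–CH2 of a C2-symmetric diester. The ring would be bought ready-made as the bis(methyl ketal) A1 (3,5-dimethoxy-3,5-dimethyl-1,2-dioxolane). A confined chiral silylium imidodiphosphorimidate would ionise the two methoxy groups in turn, and each ring peroxycarbenium ion would be trapped by the silyl ketene acetal A2, giving the diester A3 with no ring closure at all.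
- Merits: the peroxide comes from the cheapest possible source, both stereocentres are set catalytically, and a stereodefined core is reached in two or three steps.
- Weak points: the second substitution must give the trans product against whatever bias the first substituent imposes on a nearly planar five-membered cation, and tertiary peroxycarbenium ions can fragment.
- Weak points for this target: A3 then has to be desymmetrised statistically, and one CH2CO2Me arm has to become C1'–C15'. That means reducing an ester to a methylene and building thirteen carbons, three alkenes included, with hydrides and organometallics forbidden.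
- Comparison: in step count to the ring this road is clearly better (about three steps against fifteen). The chosen plan sets against it two stereocentres fixed by a reaction of known reliability, a chain built with a Grignard coupling and a strongly basic olefination, and a peroxide that lives for four steps only.

**Alternative 2:** The cut is at both ring C–O bonds, O1–C5 and O2–C3. A silyl triflate would activate the C2-symmetric bis-oxetane A4; hydrogen peroxide A5 would open one oxetane at its tertiary carbon, and the new hydroperoxide would open the second oxetane 5-exo, giving the dioxolane diol A6 with inversion at both carbons.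
- Merits: both bond-forming events have direct precedent for 2,2-disubstituted oxetanes, no nitrogen chemistry is needed, and the stereocentres would come from the enantiomer of 7, that is from the same epoxidation chemistry.
- Weak points: substitution at a fully substituted carbon can leak through ionisation at either centre. A4 is also harder to reach than it looks: once both primary hydroxyls of the tetraol are activated, each tertiary alkoxide can close a six-membered ether onto the far arm in competition with the oxetane on its own arm.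
- Weak points for this target: A6 is again a symmetric diol to be differentiated with the peroxide present, and the whole of C3'–C15' must then be built under peroxide constraints.
- Comparison: on precedent for the O–O-delivering step this road is ahead of the chosen one, whose ring contraction is untested. The chosen plan sets against it that no C–O bond is broken, so there is no ionisation leak, and that all chain chemistry is done before a peroxide exists.

**Alternative 3:** The cut is at C4–C5 and O2–C3, a formal [3+2] annulation. A silylium imidodiphosphorimidate ion pair would abstract methoxide from the triethylsilylperoxy ketal A7. The alkene CH2 of methyl 3-methylbut-3-enoate A8 would attack C5, and the silylperoxy oxygen would capture the C3 cation, giving the alkynyl dioxolane ester A9.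
- Merits: this is the most convergent and shortest road. The ring, both stereocentres and the ester arm arise in one step, and A9 lacks only C9'–C15'.
- Weak points: the catalyst must distinguish methyl from a straight alkyl chain at an acyclic tertiary peroxycarbenium ion and also control the trans relationship at a second tertiary cation, which can instead lose a proton towards the ester.
- Weak points for this target: turning the terminal alkyne into the (E,E)-diene needs a hydrometalation and a cross-coupling beside the peroxide and the ester.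
- Comparison: in step economy and convergence this road is better than the chosen plan, by perhaps ten steps. The chosen plan sets against it that its stereochemistry rests on no unknown selectivity: the one untested step creates no stereocentre.

Key step: step 15

Assumption: 3,3-di-tert-butyloxaziridine is treated as a stock electrophilic aminating reagent, and the Grignard reagent 11 is made and consumed within step 7.

## Route

Step 1
Reactants: 1 propargyl bromide (3-bromoprop-1-yne); 2 ethynylmagnesium bromide
Product: 3 penta-1,4-diyne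
Conditions: CuCl (cat.), THF, 0 °C → rt; THF washed out with water, 3 kept as a solution in ClCH2CH2Cl
Reagents that add atoms: none
Why: Copper-catalysed propargylation of an alkynyl Grignard reagent forms the central CH2–C(sp) bond; the volatile skipped diyne is not concentrated but carried on in solution.

Step 2
Reactants: 3 penta-1,4-diyne
Product: 5 (2E,5E)-3,5-dimethylhepta-2,5-diene-1,7-diol, via bis(alkenylalane) 4 (not isolated)
Conditions: Me3Al, Cp2ZrCl2, ClCH2CH2Cl, 0 °C → rt; then (CH2O)n, 0 °C → rt
Reagents that add atoms: trimethylaluminium C[Al](C)C; formaldehyde (as paraformaldehyde) C=O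
Why: Zirconium-catalysed methylalumination (Negishi carboalumination) of each terminal alkyne is syn and puts aluminium on the terminal carbon, so hydroxymethylation of both C–Al bonds with retention should give the (E,E)-diene diol with each methyl cis to its CH2OH group.

Step 3
Reactants: 5 (2E,5E)-3,5-dimethylhepta-2,5-diene-1,7-diol
Product: 6 (2R,3R,5R,6R)-2,3:5,6-diepoxy-3,5-dimethylheptane-1,7-diol
Conditions: Ti(OiPr)4, D-(−)-diethyl tartrate, t-BuOOH, 4 Å molecular sieves, CH2Cl2, −20 °C
Reagents that add atoms: tert-butyl hydroperoxide CC(C)(C)OO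
Why: Sharpless asymmetric epoxidation of both allylic alcohols; for (E)-3-methylalk-2-en-1-ols the L-(+)-tartrate gives the (2S,3S)-epoxide, so the D-(−)-tartrate should give (2R,3R) at each end. A wrong-face event at one end gives a separable meso-type diastereomer, so the C2-symmetric product should be of very high enantiomeric purity; this step fixes the configuration of both future ring carbons.

Step 4
Reactants: 6 (2R,3R,5R,6R)-2,3:5,6-diepoxy-3,5-dimethylheptane-1,7-diol
Product: 7 (3S,5S)-3,5-dimethylheptane-1,3,5,7-tetraol
Conditions: NaAlH2(OCH2CH2OMe)2, THF, 0 °C → rt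
Reagents that add atoms: none
Why: Hydroxyl-directed hydride opening of 2,3-epoxy alcohols delivers hydride to C2 and C6, the secondary epoxide carbons, so both tertiary C–O bonds and their configurations are kept and two 1,3-diol units result.

Step 5
Reactants: 7 (3S,5S)-3,5-dimethylheptane-1,3,5,7-tetraol
Product: 8 (3S,5S)-3,5-dimethyl-7-[(triisopropylsilyl)oxy]heptane-1,3,5-triol
Conditions: TIPSCl (0.5 equiv), imidazole, DMF, 0 °C; excess 7 recovered
Reagents that add atoms: chlorotriisopropylsilane CC(C)[Si](Cl)(C(C)C)C(C)C
Why: Silylation of one of two homotopic primary hydroxyls; the tertiary hydroxyls do not react, and an excess of 7 keeps bis-silylation low. The bulky triisopropylsilyl group is chosen because it should not migrate to a neighbouring tertiary alkoxide in step 8.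

Step 6
Reactants: 8 (3S,5S)-3,5-dimethyl-7-[(triisopropylsilyl)oxy]heptane-1,3,5-triol
Product: 9 (3S,5S)-3,5-dihydroxy-3,5-dimethyl-7-[(triisopropylsilyl)oxy]heptyl 4-methylbenzenesulfonate
Conditions: TsCl, pyridine, CH2Cl2, 0 °C
Reagents that add atoms: 4-methylbenzenesulfonyl chloride Cc1ccc(cc1)S(Cl)(=O)=O
Why: Sulfonylation is selective for the only primary hydroxyl; tertiary hydroxyls are inert to TsCl under these conditions.

Step 7
Reactants: 9 (3S,5S)-3,5-dihydroxy-3,5-dimethyl-7-[(triisopropylsilyl)oxy]heptyl 4-methylbenzenesulfonate; 10 6-bromohex-1-ene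
Product: 12 (3S,5S)-3,5-dimethyl-1-[(triisopropylsilyl)oxy]tridec-12-ene-3,5-diol, via hex-5-en-1-ylmagnesium bromide 11 (not isolated)
Conditions: 10, Mg, THF; then 9, Li2CuCl4 (cat.), THF, −78 → 0 °C (4 equiv of 11)
Reagents that add atoms: none
Why: Copper-catalysed coupling of a primary tosylate with a primary alkyl Grignard reagent (Kochi–Schlosser type) forms C2'–C3'; two equivalents of 11 are spent on the tertiary hydroxyls, whose magnesium alkoxides should be too weakly nucleophilic at low temperature to displace the tosylate first.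

Step 8
Reactants: 12 (3S,5S)-3,5-dimethyl-1-[(triisopropylsilyl)oxy]tridec-12-ene-3,5-diol
Product: 14 (3S,5S)-3,5-bis(aminooxy)-3,5-dimethyl-1-[(triisopropylsilyl)oxy]tridec-12-ene, via dipotassium dialkoxide 13 (not isolated)
Conditions: KH (2.2 equiv), THF–DMPU, 0 °C; then 3,3-di-tert-butyloxaziridine, −40 °C → rt
Reagents that add atoms: 3,3-di-tert-butyloxaziridine CC(C)(C)C1(NO1)C(C)(C)C
Why: Electrophilic amination of alkoxides by an N–H oxaziridine, a reaction known for tertiary alkoxides: each oxygen attacks nitrogen and the hindered ketone that is released cannot condense with the product. No C–O bond is touched, so both centres keep their configuration; the step is placed here because no base-sensitive skipped polyene exists yet.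

Step 9
Reactants: 14 (3S,5S)-3,5-bis(aminooxy)-3,5-dimethyl-1-[(triisopropylsilyl)oxy]tridec-12-ene
Product: 15 (3S,5S)-3,5-dimethyl-3,5-bis(phthalimidooxy)-1-[(triisopropylsilyl)oxy]tridec-12-ene
Conditions: phthalic anhydride, Et3N (cat.), toluene, 110 °C, Dean–Stark
Reagents that add atoms: phthalic anhydride O=C1OC(=O)c2ccccc12
Why: Condensation of both O-alkylhydroxylamines to N-alkoxyphthalimides removes the nucleophilic NH2 groups before an aldehyde enters the molecule, and the imides can later be cleaved without acid.

Step 10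
Reactants: 15 (3S,5S)-3,5-dimethyl-3,5-bis(phthalimidooxy)-1-[(triisopropylsilyl)oxy]tridec-12-ene
Product: 16 (2E,10S,12S)-10,12-dimethyl-10,12-bis(phthalimidooxy)-14-[(triisopropylsilyl)oxy]tetradec-2-enal
Conditions: crotonaldehyde (excess), second-generation Hoveyda–Grubbs catalyst RuCl2(H2IMes)(=CH-C6H4-2-OiPr) (cat.), CH2Cl2, 40 °C
Reagents that add atoms: (E)-but-2-enal C/C=C/C=O
Why: Olefin cross-metathesis of a terminal alkene with an excess of an electron-poor enal; the conjugated (E)-enal is the expected product, and any homodimer of 15 is returned to the catalytic cycle.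

Step 11
Reactants: 17 (Z)-hex-3-en-1-ol
Product: 18 5-[(3Z)-hex-3-en-1-ylsulfanyl]-1-phenyl-1H-tetrazole
Conditions: 1-phenyl-1H-tetrazole-5-thiol, PPh3, DIAD, THF, 0 °C → rt
Reagents that add atoms: 1-phenyl-1H-tetrazole-5-thiol Sc1nnnn1-c1ccccc1
Why: Mitsunobu thioetherification of a primary alcohol with an acidic heteroaryl thiol; the remote (Z)-alkene is not involved.

Step 12
Reactants: 18 5-[(3Z)-hex-3-en-1-ylsulfanyl]-1-phenyl-1H-tetrazole
Product: 19 5-[(3Z)-hex-3-ene-1-sulfonyl]-1-phenyl-1H-tetrazole
Conditions: H2O2 (30% aq), (NH4)6Mo7O24·4H2O (cat.), EtOH, 0 °C → rt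
Reagents that add atoms: hydrogen peroxide OO
Why: Molybdate-catalysed oxidation of sulfide to sulfone; sulfur is oxidised far faster than an isolated disubstituted alkene is epoxidised.

Step 13
Reactants: 16 (2E,10S,12S)-10,12-dimethyl-10,12-bis(phthalimidooxy)-14-[(triisopropylsilyl)oxy]tetradec-2-enal; 19 5-[(3Z)-hex-3-ene-1-sulfonyl]-1-phenyl-1H-tetrazole
Product: 21 (3S,5S,12E,14E,17Z)-3,5-dimethyl-3,5-bis(phthalimidooxy)-1-[(triisopropylsilyl)oxy]icosa-12,14,17-triene, via potassium sulfonyl carbanion 20 (not isolated)
Conditions: 19, KN(SiMe3)2, DME, −78 °C; solution added to 16 in DME, −78 °C → rt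
Reagents that add atoms: none
Why: Julia–Kocienski olefination: addition of the metallated phenyltetrazolyl sulfone to the enal, Smiles rearrangement and loss of SO2 and tetrazolone form C9'=C10', and this sulfone type with a potassium counter-ion in DME should favour the E geometry. Inverse addition at −78 °C keeps the carbanion from meeting the imide carbonyls in excess; a minor (9'Z)-isomer would be removed on AgNO3-impregnated silica.

Step 14
Reactants: 21 (3S,5S,12E,14E,17Z)-3,5-dimethyl-3,5-bis(phthalimidooxy)-1-[(triisopropylsilyl)oxy]icosa-12,14,17-triene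
Product: 22 (3S,5S,12E,14E,17Z)-3,5-bis(aminooxy)-3,5-dimethyl-1-[(triisopropylsilyl)oxy]icosa-12,14,17-triene
Conditions: MeNHNH2, CH2Cl2, 0 °C → rt, under argon
Reagents that add atoms: none
Why: Hydrazinolysis of N-alkoxyphthalimides (Ing–Manske type) frees both aminooxy groups under neutral conditions; air is excluded so that no diimide can form and reduce the triene.

Step 15
Reactants: 22 (3S,5S,12E,14E,17Z)-3,5-bis(aminooxy)-3,5-dimethyl-1-[(triisopropylsilyl)oxy]icosa-12,14,17-triene
Product: 25 triisopropyl{2-[(3S,5S)-3,5-dimethyl-5-[(7E,9E,12Z)-pentadeca-7,9,12-trien-1-yl]-1,2-dioxolan-3-yl]ethoxy}silane, via cyclic dialkoxyhydrazine 23 (not isolated), via cyclic hyponitrite 24 (not isolated)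
Conditions: PhI(OAc)2 (2.2 equiv, added slowly), CH2Cl2 (high dilution, about 0.005 M), −40 °C → rt, then 40 °C until gas evolution ends
Reagents that add atoms: none
Why: Proposed new method: ligand exchange at trivalent iodine makes one aminooxy nitrogen electrophilic, and the second aminooxy nitrogen, held close by the two quaternary carbons, displaces iodobenzene to give the cyclic N,N'-dialkoxyhydrazine 23 in a seven-membered closure (ring O–N–N–O–C5–C4–C3, nitrogen attacking nitrogen). A second equivalent of oxidant dehydrogenates 23 to the ring-constrained cis-hyponitrite 24, which cannot relax to the more stable trans form and should lose N2 at or a little above room temperature. Extrusion leaves a singlet pair of tertiary alkoxyl radicals on O1 and O2, three carbons apart, whose recombination closes the five-membered 1,2-dioxolane, so that the overall event is a seven-to-five ring contraction. The closest known reactions are the oxidation of O-alkylhydroxylamines to open-chain dialkyl hyponitrites, the thermolysis of such hyponitrites to N2 and caged alkoxyl radicals that partly recombine to dialkyl peroxides, and the Pb(OAc)4 oxidation of 1,3-bis(hydroperoxides) to 1,2-dioxolanes with loss of O2. No stereocentre is created: neither C3–O nor C5–O is broken at any stage, so both quaternary centres keep the configuration fixed in step 3. The step needs intramolecular N–N coupling to outrun bimolecular hyponitrite formation and addition of an oxidised nitrogen to the 7',9'-diene; high dilution, slow addition of the oxidant and the gem-dialkyl effect of C3 and C5 should secure this. It also needs radical-pair collapse to outrun β-scission and 1,5-hydrogen transfer, which the three-atom tether and the singlet state of a thermally born pair favour; the same diradical is the one that recloses in the reversible O–O homolysis of 1,2-dioxolanes. Loss of N2O is not expected, because it would require C–O cleavage and closure of an oxetane.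

Step 16
Reactants: 25 triisopropyl{2-[(3S,5S)-3,5-dimethyl-5-[(7E,9E,12Z)-pentadeca-7,9,12-trien-1-yl]-1,2-dioxolan-3-yl]ethoxy}silane
Product: 26 2-[(3S,5S)-3,5-dimethyl-5-[(7E,9E,12Z)-pentadeca-7,9,12-trien-1-yl]-1,2-dioxolan-3-yl]ethan-1-ol
Conditions: Bu4NF, AcOH, THF, 0 °C → rt
Reagents that add atoms: none
Why: Fluoride cleavage of the primary silyl ether; the tetrasubstituted dioxolane has no hydrogen on its oxygen-bearing carbons and so offers no path for base-induced peroxide fragmentation.

Step 17
Reactants: 26 2-[(3S,5S)-3,5-dimethyl-5-[(7E,9E,12Z)-pentadeca-7,9,12-trien-1-yl]-1,2-dioxolan-3-yl]ethan-1-ol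
Product: 27 2-[(3R,5S)-3,5-dimethyl-5-[(7E,9E,12Z)-pentadeca-7,9,12-trien-1-yl]-1,2-dioxolan-3-yl]acetaldehyde
Conditions: Dess–Martin periodinane, NaHCO3, CH2Cl2, 0 °C → rt
Reagents that add atoms: none
Why: Dess–Martin oxidation of a primary alcohol under buffered, non-basic conditions that spare the dialkyl peroxide and the triene; the β-peroxy aldehyde is used at once to avoid elimination (the descriptor at C3 changes by priority only).

Step 18
Reactants: 27 2-[(3R,5S)-3,5-dimethyl-5-[(7E,9E,12Z)-pentadeca-7,9,12-trien-1-yl]-1,2-dioxolan-3-yl]acetaldehyde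
Product: 28 2-[(3R,5S)-3,5-dimethyl-5-[(7E,9E,12Z)-pentadeca-7,9,12-trien-1-yl]-1,2-dioxolan-3-yl]acetic acid
Conditions: NaClO2, NaH2PO4, 2-methylbut-2-ene, t-BuOH–H2O, 0 °C → rt
Reagents that add atoms: sodium chlorite [Na+].[O-]Cl=O
Why: Pinnick oxidation of the aldehyde to the acid at weakly acidic pH; the alkene scavenger takes up hypochlorous acid before it can add to the triene.

Step 19
Reactants: 28 2-[(3R,5S)-3,5-dimethyl-5-[(7E,9E,12Z)-pentadeca-7,9,12-trien-1-yl]-1,2-dioxolan-3-yl]acetic acid
Product: 29 methyl 2-[(3R,5S)-3,5-dimethyl-5-[(7E,9E,12Z)-pentadeca-7,9,12-trien-1-yl]-1,2-dioxolan-3-yl]acetate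
Conditions: Me3SiCHN2, MeOH–toluene, 0 °C
Reagents that add atoms: (trimethylsilyl)diazomethane C[Si](C)(C)C=[N+]=[N-]
Why: Esterification with (trimethylsilyl)diazomethane in methanol is neutral and avoids the basic conditions under which a β-peroxy ester could lose the peroxide by elimination.

## Compound list

1 | propargyl bromide (3-bromoprop-1-yne) | C#CCBr | starting material
2 | ethynylmagnesium bromide | C#C[Mg]Br | starting material
3 | penta-1,4-diyne | C#CCC#C | intermediate
4 | (1E,4E)-(2,4-dimethylpenta-1,4-diene-1,5-diyl)bis(dimethylalumane) | C[Al](C)/C=C(\C)C/C(C)=C/[Al](C)C | intermediate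
5 | (2E,5E)-3,5-dimethylhepta-2,5-diene-1,7-diol | OC/C=C(\C)C/C(C)=C/CO | intermediate
6 | (2R,3R,5R,6R)-2,3:5,6-diepoxy-3,5-dimethylheptane-1,7-diol | OC[C@H]1O[C@]1(C)C[C@@]2(C)O[C@@H]2CO | intermediate
7 | (3S,5S)-3,5-dimethylheptane-1,3,5,7-tetraol | OCC[C@@](O)(C)C[C@](C)(CCO)O | intermediate
8 | (3S,5S)-3,5-dimethyl-7-[(triisopropylsilyl)oxy]heptane-1,3,5-triol | OCC[C@@](O)(C)C[C@](C)(CCO[Si](C(C)C)(C(C)C)C(C)C)O | intermediate
9 | (3S,5S)-3,5-dihydroxy-3,5-dimethyl-7-[(triisopropylsilyl)oxy]heptyl 4-methylbenzenesulfonate | Cc1ccc(cc1)S(=O)(=O)OCC[C@@](O)(C)C[C@](C)(CCO[Si](C(C)C)(C(C)C)C(C)C)O | intermediate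
10 | 6-bromohex-1-ene | C=CCCCCBr | starting material
11 | hex-5-en-1-ylmagnesium bromide | C=CCCCC[Mg]Br | intermediate
12 | (3S,5S)-3,5-dimethyl-1-[(triisopropylsilyl)oxy]tridec-12-ene-3,5-diol | C=CCCCCCC[C@@](O)(C)C[C@](C)(CCO[Si](C(C)C)(C(C)C)C(C)C)O | intermediate
13 | dipotassium (3S,5S)-3,5-dimethyl-1-[(triisopropylsilyl)oxy]tridec-12-ene-3,5-diolate | [K+].[K+].C=CCCCCCC[C@@]([O-])(C)C[C@](C)(CCO[Si](C(C)C)(C(C)C)C(C)C)[O-] | intermediate
14 | (3S,5S)-3,5-bis(aminooxy)-3,5-dimethyl-1-[(triisopropylsilyl)oxy]tridec-12-ene | C=CCCCCCC[C@@](ON)(C)C[C@](C)(CCO[Si](C(C)C)(C(C)C)C(C)C)ON | intermediate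
15 | (3S,5S)-3,5-dimethyl-3,5-bis(phthalimidooxy)-1-[(triisopropylsilyl)oxy]tridec-12-ene | C=CCCCCCC[C@@](ON1C(=O)c2ccccc2C1=O)(C)C[C@](C)(CCO[Si](C(C)C)(C(C)C)C(C)C)ON1C(=O)c2ccccc2C1=O | intermediate
16 | (2E,10S,12S)-10,12-dimethyl-10,12-bis(phthalimidooxy)-14-[(triisopropylsilyl)oxy]tetradec-2-enal | O=C/C=C/CCCCCC[C@@](ON1C(=O)c2ccccc2C1=O)(C)C[C@](C)(CCO[Si](C(C)C)(C(C)C)C(C)C)ON1C(=O)c2ccccc2C1=O | intermediate
17 | (Z)-hex-3-en-1-ol | CC/C=C\CCO | starting material
18 | 5-[(3Z)-hex-3-en-1-ylsulfanyl]-1-phenyl-1H-tetrazole | CC/C=C\CCSc1nnnn1-c1ccccc1 | intermediate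
19 | 5-[(3Z)-hex-3-ene-1-sulfonyl]-1-phenyl-1H-tetrazole | CC/C=C\CCS(=O)(=O)c1nnnn1-c1ccccc1 | intermediate
20 | potassium (3Z)-1-[(1-phenyl-1H-tetrazol-5-yl)sulfonyl]hex-3-en-1-ide | [K+].CC/C=C\C[CH-]S(=O)(=O)c1nnnn1-c1ccccc1 | intermediate
21 | (3S,5S,12E,14E,17Z)-3,5-dimethyl-3,5-bis(phthalimidooxy)-1-[(triisopropylsilyl)oxy]icosa-12,14,17-triene | CC/C=C\C/C=C/C=C/CCCCCC[C@@](ON1C(=O)c2ccccc2C1=O)(C)C[C@](C)(CCO[Si](C(C)C)(C(C)C)C(C)C)ON1C(=O)c2ccccc2C1=O | intermediate
22 | (3S,5S,12E,14E,17Z)-3,5-bis(aminooxy)-3,5-dimethyl-1-[(triisopropylsilyl)oxy]icosa-12,14,17-triene | CC/C=C\C/C=C/C=C/CCCCCC[C@@](ON)(C)C[C@](C)(CCO[Si](C(C)C)(C(C)C)C(C)C)ON | intermediate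
23 | (5S,7S)-5,7-dimethyl-5-[(7E,9E,12Z)-pentadeca-7,9,12-trien-1-yl]-7-{2-[(triisopropylsilyl)oxy]ethyl}-1,4,2,3-dioxadiazepane | CC/C=C\C/C=C/C=C/CCCCCC[C@@]1(C)C[C@](C)(CCO[Si](C(C)C)(C(C)C)C(C)C)ONNO1 | intermediate
24 | (5S,7S)-5,7-dimethyl-5-[(7E,9E,12Z)-pentadeca-7,9,12-trien-1-yl]-7-{2-[(triisopropylsilyl)oxy]ethyl}-6,7-dihydro-5H-1,4,2,3-dioxadiazepine | CC/C=C\C/C=C/C=C/CCCCCC[C@@]1(C)C[C@](C)(CCO[Si](C(C)C)(C(C)C)C(C)C)ON=NO1 | intermediate
25 | triisopropyl{2-[(3S,5S)-3,5-dimethyl-5-[(7E,9E,12Z)-pentadeca-7,9,12-trien-1-yl]-1,2-dioxolan-3-yl]ethoxy}silane | CC/C=C\C/C=C/C=C/CCCCCC[C@@]1(C)C[C@](C)(CCO[Si](C(C)C)(C(C)C)C(C)C)OO1 | intermediate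
26 | 2-[(3S,5S)-3,5-dimethyl-5-[(7E,9E,12Z)-pentadeca-7,9,12-trien-1-yl]-1,2-dioxolan-3-yl]ethan-1-ol | CC/C=C\C/C=C/C=C/CCCCCC[C@@]1(C)C[C@](C)(CCO)OO1 | intermediate
27 | 2-[(3R,5S)-3,5-dimethyl-5-[(7E,9E,12Z)-pentadeca-7,9,12-trien-1-yl]-1,2-dioxolan-3-yl]acetaldehyde | CC/C=C\C/C=C/C=C/CCCCCC[C@@]1(C)C[C@](C)(CC=O)OO1 | intermediate
28 | 2-[(3R,5S)-3,5-dimethyl-5-[(7E,9E,12Z)-pentadeca-7,9,12-trien-1-yl]-1,2-dioxolan-3-yl]acetic acid | CC/C=C\C/C=C/C=C/CCCCCC[C@@]1(C)C[C@](C)(CC(=O)O)OO1 | intermediate
29 | methyl 2-[(3R,5S)-3,5-dimethyl-5-[(7E,9E,12Z)-pentadeca-7,9,12-trien-1-yl]-1,2-dioxolan-3-yl]acetate | CC/C=C\C/C=C/C=C/CCCCCC[C@@]1(C)C[C@](C)(CC(=O)OC)OO1 | target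

## Step count and least certain steps

Total: 19 steps. Longest linear sequence: 17 steps (steps 1–10 and 13–19); steps 11–12 make the sulfone 19.

**Step 15 (key step, the one carrying the new method).**
- What may go wrong: oligomerisation by intermolecular N–N coupling; addition of an oxidised nitrogen to the diene; consumption of the alkoxyl radical pair by β-scission or 1,5-hydrogen transfer instead of O–O coupling; or a hyponitrite that loses N2 only at a temperature the triene does not tolerate. None of these has been tested on a cyclic case.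
- Fallback, by known reaction types only and with the peroxide oxygens taken from H2O2: it sets out from 5 and rejoins the route at 25.
  - Monosilylation of 5 (NaH, TIPSCl) gives (2E,5E)-3,5-dimethyl-7-[(triisopropylsilyl)oxy]hepta-2,5-dien-1-ol F1.
  - Sharpless epoxidation of the one remaining allylic alcohol with L-(+)-diethyl tartrate gives [(2S,3S)-3-methyl-3-{(2E)-2-methyl-4-[(triisopropylsilyl)oxy]but-2-en-1-yl}oxiran-2-yl]methanol F2. NaAlH2(OCH2CH2OMe)2 then gives (3S,5E)-3,5-dimethyl-7-[(triisopropylsilyl)oxy]hept-5-ene-1,3-diol F3, whose carbinol carbon is arranged opposite to that of the main route.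
  - Tosylation of the primary hydroxyl gives (3S,5E)-3-hydroxy-3,5-dimethyl-7-[(triisopropylsilyl)oxy]hept-5-en-1-yl 4-methylbenzenesulfonate F4, and KOtBu closes triisopropyl({(2E)-3-methyl-4-[(2S)-2-methyloxetan-2-yl]but-2-en-1-yl}oxy)silane F5. No second alkoxide is present, so no larger ring can form.
  - Ethereal H2O2 with Me3SiOTf opens the oxetane at its tertiary carbon with inversion to (3R,5E)-3-hydroperoxy-3,5-dimethyl-7-[(triisopropylsilyl)oxy]hept-5-en-1-ol F6; this carbon becomes C5 of the target.
  - Hg(OAc)2, then KBr, closes the ring by 5-exo peroxymercuration of the trisubstituted alkene to bromo{1-[5-(2-hydroxyethyl)-3,5-dimethyl-1,2-dioxolan-3-yl]-2-[(triisopropylsilyl)oxy]ethyl}mercury F7. NaBH4 removes mercury to give 2-[(3S,5S)-3,5-dimethyl-5-{2-[(triisopropylsilyl)oxy]ethyl}-1,2-dioxolan-3-yl]ethan-1-ol F8. C3 is set in this cyclisation without reagent control, and the cis-dimethyl isomer has to be separated.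
  - The chain is then added with peroxide-tolerant reactions only. Dess–Martin oxidation gives 2-[(3R,5S)-3,5-dimethyl-5-{2-[(triisopropylsilyl)oxy]ethyl}-1,2-dioxolan-3-yl]acetaldehyde F9. Wittig reaction with the ylide of [4-(1,3-dioxolan-2-yl)butyl]triphenylphosphonium bromide gives triisopropyl{2-[(3S,5S)-5-[(2Z)-6-(1,3-dioxolan-2-yl)hex-2-en-1-yl]-3,5-dimethyl-1,2-dioxolan-3-yl]ethoxy}silane F10. Diimide (from potassium azodicarboxylate and AcOH) gives triisopropyl{2-[(3S,5S)-5-[6-(1,3-dioxolan-2-yl)hexyl]-3,5-dimethyl-1,2-dioxolan-3-yl]ethoxy}silane F11. Mild acid hydrolysis of the acetal gives 7-[(3S,5S)-3,5-dimethyl-5-{2-[(triisopropylsilyl)oxy]ethyl}-1,2-dioxolan-3-yl]heptanal F12. Ph3P=CHCHO gives (2E)-9-[(3S,5S)-3,5-dimethyl-5-{2-[(triisopropylsilyl)oxy]ethyl}-1,2-dioxolan-3-yl]non-2-enal F13. Julia–Kocienski olefination of F13 with 19, as in step 13, gives 25.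

**Step 8 (double amination of a hindered 1,3-dialkoxide).**
- What may go wrong: proton transfer from the N–H oxaziridine to the tertiary alkoxide instead of nitrogen transfer, or a stall after the first amination because the remaining alkoxide is tied up in an aggregate with its neighbour.
- Fallback: from 12 the two N–O bonds are made one at a time with a different class of nitrogen electrophile. NaH (1 equiv) and ethereal NH2Cl (displacement of chloride at nitrogen, the classical route to O-tert-alkylhydroxylamines) give the regioisomeric mono(aminooxy) alcohols (3S,5S)-5-(aminooxy)-3,5-dimethyl-1-[(triisopropylsilyl)oxy]tridec-12-en-3-ol F14 and (3S,5S)-3-(aminooxy)-3,5-dimethyl-1-[(triisopropylsilyl)oxy]tridec-12-en-5-ol F15. These are not separated; a second pass through the same operation brings both to 14.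

**Step 2 (double carboalumination of a volatile skipped diyne).**
- What may go wrong: metalation or isomerisation at the doubly propargylic CH2, incomplete reaction at the second alkyne, and loss of the volatile diyne during removal of THF.
- Fallback: from 1, the two alkenes are made in sequence on a stable silyl diyne. Coupling of 1 with (trimethylsilyl)ethynylmagnesium bromide (CuCl) gives trimethyl(penta-1,4-diyn-1-yl)silane F16. Carboalumination of its free terminal alkyne and hydroxymethylation give (2E)-3-methyl-6-(trimethylsilyl)hex-2-en-5-yn-1-ol F17. K2CO3 in MeOH removes silicon to give (2E)-3-methylhex-2-en-5-yn-1-ol F18. A second carboalumination–hydroxymethylation, with one more equivalent of Me3Al for the hydroxyl, gives 5.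

**Step 13 (Julia–Kocienski olefination beside two imides).**
- What may go wrong: incomplete E-selectivity at C9'=C10', attack of the carbanion on an imide carbonyl, or base-induced migration of the new skipped triene during warming.
- Fallback: from 15 and 17, rejoining at 21, the diene is assembled by forming its central single bond from two alkenes of fixed geometry. Cross-metathesis of 15 with vinylboronic acid pinacol ester gives 2,2'-{[(3S,5S,12E)-3,5-dimethyl-13-(4,4,5,5-tetramethyl-1,3,2-dioxaborolan-2-yl)-1-[(triisopropylsilyl)oxy]tridec-12-ene-3,5-diyl]bis(oxy)}bis(isoindoline-1,3-dione) F19. Dess–Martin oxidation of 17 gives (3Z)-hex-3-enal F20, which is used at once, and Takai olefination (CHI3, CrCl2) gives (1E,4Z)-1-iodohepta-1,4-diene F21. Suzuki–Miyaura coupling of F19 with F21 (Pd(PPh3)4, K3PO4, THF–H2O, rt) gives 21.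

**Step 7 (copper-catalysed coupling with two free tertiary alkoxides).**
- What may go wrong: intramolecular O-alkylation, above all closure of a six-membered ether by the C3 alkoxide onto the tosylate-bearing carbon, competing with C–C coupling.
- Fallback: from 9, rejoining at 12, the alkoxides are taken out of play. Me3SiCl and imidazole give (3S,5S)-3,5-dimethyl-7-[(triisopropylsilyl)oxy]-3,5-bis[(trimethylsilyl)oxy]heptyl 4-methylbenzenesulfonate F22. Coupling with 11 under Li2CuCl4 catalysis gives (3S,5S)-3,5-dimethyl-1-[(triisopropylsilyl)oxy]-3,5-bis[(trimethylsilyl)oxy]tridec-12-ene F23. Citric acid in MeOH removes the two tertiary trimethylsilyl groups, but not the triisopropylsilyl ether, to give 12.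

## Further compounds

F1 | step 15 | (2E,5E)-3,5-dimethyl-7-[(triisopropylsilyl)oxy]hepta-2,5-dien-1-ol | OC/C=C(\C)C/C(C)=C/CO[Si](C(C)C)(C(C)C)C(C)C
F2 | step 15 | [(2S,3S)-3-methyl-3-{(2E)-2-methyl-4-[(triisopropylsilyl)oxy]but-2-en-1-yl}oxiran-2-yl]methanol | OC[C@@H]1O[C@@]1(C)C/C(C)=C/CO[Si](C(C)C)(C(C)C)C(C)C
F3 | step 15 | (3S,5E)-3,5-dimethyl-7-[(triisopropylsilyl)oxy]hept-5-ene-1,3-diol | OCC[C@](O)(C)C/C(C)=C/CO[Si](C(C)C)(C(C)C)C(C)C
F4 | step 15 | (3S,5E)-3-hydroxy-3,5-dimethyl-7-[(triisopropylsilyl)oxy]hept-5-en-1-yl 4-methylbenzenesulfonate | Cc1ccc(cc1)S(=O)(=O)OCC[C@](O)(C)C/C(C)=C/CO[Si](C(C)C)(C(C)C)C(C)C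
F5 | step 15 | triisopropyl({(2E)-3-methyl-4-[(2S)-2-methyloxetan-2-yl]but-2-en-1-yl}oxy)silane | C[C@@]1(CCO1)C/C(C)=C/CO[Si](C(C)C)(C(C)C)C(C)C
F6 | step 15 | (3R,5E)-3-hydroperoxy-3,5-dimethyl-7-[(triisopropylsilyl)oxy]hept-5-en-1-ol | OCC[C@@](OO)(C)C/C(C)=C/CO[Si](C(C)C)(C(C)C)C(C)C
F7 | step 15 | bromo{1-[5-(2-hydroxyethyl)-3,5-dimethyl-1,2-dioxolan-3-yl]-2-[(triisopropylsilyl)oxy]ethyl}mercury, trans-dimethyl isomer | OCC[C@@]1(C)C[C@](C)(C([Hg]Br)CO[Si](C(C)C)(C(C)C)C(C)C)OO1
F8 | step 15 | 2-[(3S,5S)-3,5-dimethyl-5-{2-[(triisopropylsilyl)oxy]ethyl}-1,2-dioxolan-3-yl]ethan-1-ol | OCC[C@@]1(C)C[C@](C)(CCO[Si](C(C)C)(C(C)C)C(C)C)OO1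
F9 | step 15 | 2-[(3R,5S)-3,5-dimethyl-5-{2-[(triisopropylsilyl)oxy]ethyl}-1,2-dioxolan-3-yl]acetaldehyde | O=CC[C@@]1(C)C[C@](C)(CCO[Si](C(C)C)(C(C)C)C(C)C)OO1
F10 | step 15 | triisopropyl{2-[(3S,5S)-5-[(2Z)-6-(1,3-dioxolan-2-yl)hex-2-en-1-yl]-3,5-dimethyl-1,2-dioxolan-3-yl]ethoxy}silane | C1COC(O1)CCC/C=C\C[C@@]1(C)C[C@](C)(CCO[Si](C(C)C)(C(C)C)C(C)C)OO1
F11 | step 15 | triisopropyl{2-[(3S,5S)-5-[6-(1,3-dioxolan-2-yl)hexyl]-3,5-dimethyl-1,2-dioxolan-3-yl]ethoxy}silane | C1COC(O1)CCCCCC[C@@]1(C)C[C@](C)(CCO[Si](C(C)C)(C(C)C)C(C)C)OO1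
F12 | step 15 | 7-[(3S,5S)-3,5-dimethyl-5-{2-[(triisopropylsilyl)oxy]ethyl}-1,2-dioxolan-3-yl]heptanal | O=CCCCCCC[C@@]1(C)C[C@](C)(CCO[Si](C(C)C)(C(C)C)C(C)C)OO1
F13 | step 15 | (2E)-9-[(3S,5S)-3,5-dimethyl-5-{2-[(triisopropylsilyl)oxy]ethyl}-1,2-dioxolan-3-yl]non-2-enal | O=C/C=C/CCCCCC[C@@]1(C)C[C@](C)(CCO[Si](C(C)C)(C(C)C)C(C)C)OO1
F14 | step 8 | (3S,5S)-5-(aminooxy)-3,5-dimethyl-1-[(triisopropylsilyl)oxy]tridec-12-en-3-ol | C=CCCCCCC[C@@](ON)(C)C[C@](C)(CCO[Si](C(C)C)(C(C)C)C(C)C)O
F15 | step 8 | (3S,5S)-3-(aminooxy)-3,5-dimethyl-1-[(triisopropylsilyl)oxy]tridec-12-en-5-ol | C=CCCCCCC[C@@](O)(C)C[C@](C)(CCO[Si](C(C)C)(C(C)C)C(C)C)ON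
F16 | step 2 | trimethyl(penta-1,4-diyn-1-yl)silane | C#CCC#C[Si](C)(C)C
F17 | step 2 | (2E)-3-methyl-6-(trimethylsilyl)hex-2-en-5-yn-1-ol | OC/C=C(\C)CC#C[Si](C)(C)C
F18 | step 2 | (2E)-3-methylhex-2-en-5-yn-1-ol | OC/C=C(\C)CC#C
F19 | step 13 | 2,2'-{[(3S,5S,12E)-3,5-dimethyl-13-(4,4,5,5-tetramethyl-1,3,2-dioxaborolan-2-yl)-1-[(triisopropylsilyl)oxy]tridec-12-ene-3,5-diyl]bis(oxy)}bis(isoindoline-1,3-dione) | CC1(C)OB(OC1(C)C)/C=C/CCCCCC[C@@](ON1C(=O)c2ccccc2C1=O)(C)C[C@](C)(CCO[Si](C(C)C)(C(C)C)C(C)C)ON1C(=O)c2ccccc2C1=O
F20 | step 13 | (3Z)-hex-3-enal | CC/C=C\CC=O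
F21 | step 13 | (1E,4Z)-1-iodohepta-1,4-diene | CC/C=C\C/C=C/I
F22 | step 7 | (3S,5S)-3,5-dimethyl-7-[(triisopropylsilyl)oxy]-3,5-bis[(trimethylsilyl)oxy]heptyl 4-methylbenzenesulfonate | Cc1ccc(cc1)S(=O)(=O)OCC[C@@](O[Si](C)(C)C)(C)C[C@](C)(CCO[Si](C(C)C)(C(C)C)C(C)C)O[Si](C)(C)C
F23 | step 7 | (3S,5S)-3,5-dimethyl-1-[(triisopropylsilyl)oxy]-3,5-bis[(trimethylsilyl)oxy]tridec-12-ene | C=CCCCCCC[C@@](O[Si](C)(C)C)(C)C[C@](C)(CCO[Si](C(C)C)(C(C)C)C(C)C)O[Si](C)(C)C
A1 | alternative 1 | 3,5-dimethoxy-3,5-dimethyl-1,2-dioxolane | COC1(C)CC(C)(OC)OO1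
A2 | alternative 1 | 1-methoxy-1-(trimethylsilyloxy)ethene | C=C(OC)O[Si](C)(C)C
A3 | alternative 1 | dimethyl (3R,5R)-3,5-dimethyl-1,2-dioxolane-3,5-diacetate | COC(=O)C[C@@]1(C)C[C@](C)(CC(=O)OC)OO1
A4 | alternative 2 | (2R,2'R)-2,2'-methylenebis(2-methyloxetane) | C[C@@]1(CCO1)C[C@@]2(C)CCO2
A5 | alternative 2 | hydrogen peroxide | OO
A6 | alternative 2 | (3S,5S)-3,5-bis(2-hydroxyethyl)-3,5-dimethyl-1,2-dioxolane | OCC[C@@]1(C)C[C@](C)(CCO)OO1
A7 | alternative 3 | triethyl[(2-methoxydec-9-yn-2-yl)peroxy]silane | C#CCCCCCCC(C)(OC)OO[Si](CC)(CC)CC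
A8 | alternative 3 | methyl 3-methylbut-3-enoate | C=C(C)CC(=O)OC
A9 | alternative 3 | methyl 2-[(3R,5S)-3,5-dimethyl-5-(oct-7-yn-1-yl)-1,2-dioxolan-3-yl]acetate | C#CCCCCCC[C@@]1(C)C[C@](C)(CC(=O)OC)OO1
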